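The data stem from a simulated flask with constants of no real substance; scatter was added.

Read each flask below by one clock: the minutes its single product spends with reagent.

| flask | starting material | reagent | temperature | remark | time |
|---|---|---|---|---|---|
| ochre | 0.10 M | 0.095 M | 0 °C | run made earlier |  |
| violet | 0.14 M | 0.095 M | 11 °C | run made earlier |  |
| grey | 0.22 M | 0.095 M | 0 °C | run made earlier |  |
| north | 0.10 M | 0.0950 M (fed, over 5.0 min) | 5 °C | all else is in the flask from the start; the feed brings no volume worth counting | 8.0 min |
| south-east | 0.10 M (fed, over 5.0 min) | 0.0950 M |  | the addition at −35 °C, then warmed to 5 °C; the feed brings no volume worth counting | 8.0 min |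
| north-east | 0.10 M | 0.0950 M | 5 °C | everything together at the start | 8.0 min |
| south | 0.10 M (fed, over 5.0 min) | 0.0950 M | 5 °C | all else is in the flask from the start; the feed brings no volume worth counting | 8.0 min |

| run | time / min | single product / % | bis adduct / % |
|---|---|---|---|
| ochre | 0.667 | 15.5 | 2.9 |
| ochre | 1.00 | 18.3 | 0 |
| ochre | 2.00 | 23.4 | 4.0 |
| ochre | 3.00 | 26.6 | 2.7 |
| ochre | 5.00 | 25.5 | 3.9 |
| ochre | 8.00 | 27.8 | 5.7 |
| violet | 1.00 | 21.9 | 2.1 |
| violet | 2.00 | 23.5 | 3.9 |
| violet | 3.00 | 24.1 | 3.0 |
| violet | 4.00 | 23.6 | 3.8 |
| violet | 5.00 | 24.1 | 4.1 |
| violet | 6.00 | 25.4 | 4.8 |
| grey | 0.417 | 10.1 | 0 |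
| grey | 1.33 | 17.3 | 2.7 |
| grey | 2.50 | 22.9 | 0 |
| grey | 4.00 | 20.0 | 2.2 |
| grey | 5.00 | 23.1 | 2.4 |
| grey | 6.00 | 24.7 | 2.4 |

(each reading ± 1 percentage point)

- what was read earlier has a scatter of 1 percentage point, one standard deviation
- candidate steps: reagent + single product -> bis adduct + by-product; starting material + reagent -> single product + by-product; reagent + single product -> over-reaction product; starting material + by-product -> side product

- the flask that comes out highest in share of single product in single product plus bis adduct, or "all alike" when all lie within 1.5 percentage points (north / south-east / north-east / south / all alike)
- share of single product in single product plus bis adduct at the end, north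
- share of single product in single product plus bis adduct at the end, south-east
- share of single product in single product plus bis adduct at the end, north-east
- share of single product in single product plus bis adduct at the end, south

I reckoned the clock from the last reading of a run, taking the bis adduct over the single product beside it, per minute elapsed. Ochre gave 0.0256 /min at 0 °C and violet 0.0315 /min at 11 °C, a little more than ochre, both rough readings with 1 percentage point of scatter on a bis adduct of a few points. Grey gave 0.0162 /min at 0 °C, less than ochre at the same temperature, and I chose to leave it out of the mean, which would otherwise have come lower, since its 0.22 M of starting material stands further from the 0.10 M of the new flasks than violet's 0.14 M does. At 5 °C, which lies between the temperatures of ochre and violet, I took the mean of those two, 0.0286 /min. This bis clock, the bis adduct made per single product per minute, is a pseudo-first-order constant in which the falling reagent curve is replaced by its mean, and the share is then one over one plus clock times minutes.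

Two extremes can be done in the head. North-east, with everything together, runs the clock for the whole 8.0 min and gives 81.4%. South-east, if its cold feed made nothing, runs it for 3.00 min and gives 92.1%. I held that as a ceiling, since I expected reagent near its charge in the warm stretch and so a clock faster than the mean. I placed north and south between the two, north above south, whose single product meets the whole charge of reagent.

The forecast gave north 87%, south-east 90%, north-east 82.5% and south 85%, with south-east highest, and said: “The share is set mostly by how long single product sits with reagent.” Its south-east stands below my ceiling.

South-east came out highest at 84.9%, with north 81.2%, north-east 79.1% and south 77.9%.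

    reagent + single product → bis adduct + by-product (k = 0.0270 /M/s, Ea = 65.0 kJ/mol)
    starting material + reagent → single product + by-product (k = 0.0730 /M/s, Ea = 44.0 kJ/mol)
    reagent + single product → over-reaction product (k = 0.110 /M/s, Ea = 52.0 kJ/mol)
    starting material + by-product → side product (k = 0.00380 /M/s, Ea = 46.0 kJ/mol)
    (constants at 5 °C)

South-east still held 95.6% of its reagent at the change of temperature and 23.9% at 8.00 min, while north-east averaged 0.0370 M over the first 5.0 min. Read back through the clock, south-east's share is worth 6.22 min, not 3.00 min. South, at 0.0950 M of reagent, is worth 9.92 min, and its neighbour with 0.038 M of reagent gave 91.8%, worth 3.12 min.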